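**Retrosynthetic overview**
1. Endgame: free the C19 and C20 acids from tert-butyl esters while C7 stays a methyl ester. C16=CH2 comes from a Wittig reaction on a 13-silyloxy-16-ketone, and ring D (C13–C16) from SmI2 pinacol closure of a C13 ketone and a C16 aldehyde.
2. The C8 quaternary centre and the masked C13 ketone come from Birch reduction–allylation of a cis-fused 7-methoxyhexahydrofluoren-9-one (rings A, B, aromatic C). The C6 ketone is then homologated to the C7 ester and the 9(11)-alkene is hydrogenated.
3. Ring A: the key intermolecular Michael addition (C10–C1) joins an indan-2-one-1-carboxylate (fragment 1: rings B/C, C20) to tert-butyl 3-oxopent-4-enoate (fragment 2: C1–C4, C19). Knoevenagel closure (C4–C5), C6 oxidation/Zn reduction (cis A/B), C4 methylation and C3 deoxygenation follow.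
4. Fragment 1: Rh-carbenoid aromatic substitution (ring B) of a diazo β-keto ester made from 3-methoxyphenylacetic acid. Fragment 2: aldol of tert-butyl acetate with acrolein, then oxidation.
5. Ring order: C (aromatic, bought) → B → A → C dearomatised → D.

Assumption: the SMILES is read literally, so C20 on C10 is cis to H5 and H9 (A/B cis-fused; H5, H9, C7, C15, C18 and C20 share one face, called β; C19 is α); the sense of induction in step 6 is assumed from related cyclic β-keto esters and must be confirmed experimentally on 12 before going on.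

Numbering: gibberellane numbers. Ring A = C1–C5, C10. Ring B = C5, C6, C8, C9, C10. Ring C = C8, C9, C11–C14. Ring D = C8, C13–C16. C7 sits on C6, C18/C19 on C4, C20 on C10, C17 on C16.

**Step 1**
Reactants: 1 3-methoxyphenylacetic acid; 2 mono-tert-butyl malonate
Product: 4 tert-butyl 4-(3-methoxyphenyl)-3-oxobutanoate, via acyl imidazolide 3 (not isolated)
Conditions: CDI, THF, rt; then 2, MgCl2, Et3N, THF/MeCN, rt to 40 °C; 1 M HCl work-up
Reagents that add atoms: none
Why: Decarboxylative Claisen condensation (Masamune–Brooks type): the soft magnesium malonate enolate is C-acylated by the imidazolide and loses CO2 without enolising the acidic arylacetyl unit; no stereocentre forms.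

**Step 2**
Reactants: 4 tert-butyl 4-(3-methoxyphenyl)-3-oxobutanoate
Product: 5 tert-butyl 2-diazo-4-(3-methoxyphenyl)-3-oxobutanoate
Conditions: 4-acetamidobenzenesulfonyl azide, Et3N, MeCN, 0 °C to rt
Reagents that add atoms: 4-acetamidobenzenesulfonyl azide CC(=O)Nc1ccc(cc1)S(=O)(=O)N=[N+]=[N-]
Why: Regitz diazo transfer to the active methylene of a β-keto ester is general and high yielding; no stereocentre forms.

**Step 3**
Reactants: 5 tert-butyl 2-diazo-4-(3-methoxyphenyl)-3-oxobutanoate
Product: 6 tert-butyl 5-methoxy-2-oxoindane-1-carboxylate (fragment 1)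
Conditions: Rh2(OAc)4 (1 mol %), CH2Cl2, rt to reflux
Reagents that add atoms: none
Why: Intramolecular Rh-carbenoid aromatic substitution (formal aromatic C–H insertion) closes five-membered ring B at the free ortho carbon para to OMe (C9), which fixes the methoxy group at C13; the new C10–H centre is enolised and so stereochemically irrelevant.

**Step 4**
Reactants: 7 tert-butyl acetate; 8 acrolein
Product: 10 tert-butyl 3-hydroxypent-4-enoate, via lithium enolate 9 (not isolated)
Conditions: LiN(i-Pr)2, THF, −78 °C; then 8, −78 °C; AcOH quench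
Reagents that add atoms: none
Why: Intermolecular aldol addition of an ester lithium enolate goes 1,2 to acrolein at low temperature; the carbinol centre is racemic and is removed in step 5.

**Step 5**
Reactants: 10 tert-butyl 3-hydroxypent-4-enoate
Product: 11 tert-butyl 3-oxopent-4-enoate (fragment 2, Nazarov reagent)
Conditions: Dess–Martin periodinane, CH2Cl2, 0 °C to rt; used at once
Reagents that add atoms: none
Why: Dess–Martin oxidation of the allylic alcohol is neutral and mild, so the polymerisable vinyl β-keto ester survives.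

**Step 6 (key step)**
Reactants: 6 fragment 1; 11 fragment 2
Product: 12 tert-butyl (1S)-1-(5-tert-butoxy-3,5-dioxopentyl)-5-methoxy-2-oxoindane-1-carboxylate
Conditions: 9-O-(phenanthren-9-yl)cupreidine (10 mol %), CH2Cl2, −24 °C, 11 added over 6 h
Reagents that add atoms: none
Why: Organocatalytic asymmetric intermolecular Michael addition: the quinuclidine deprotonates the enolic doubly activated C10–H while the 6'-OH binds the vinyl ketone, so the C10–C1 bond and the quaternary C10 centre (S) are set under catalyst control, and slow addition lets the more acidic donor 6 outcompete self-addition of 11.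

**Step 7**
Reactants: 12 Michael adduct
Product: 13 di-tert-butyl 7-methoxy-2-oxo-2,3,4,9-tetrahydro-4aH-fluorene-1,4a-dicarboxylate (C3 ketone; C4=C5; C10 as in 12)
Conditions: piperidine (20 mol %), AcOH (20 mol %), toluene, 4 Å MS, 60 °C
Reagents that add atoms: none
Why: Intramolecular Knoevenagel (aldol) condensation of the C4 active methylene with the C5 ketone closes six-membered ring A; C10 has no α-hydrogen and the buffered amine salt avoids retro-Michael, so it is not scrambled.

**Step 8**
Reactants: 13 tricyclic enone diester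
Product: 14 di-tert-butyl 7-methoxy-2,9-dioxo-2,3,4,9-tetrahydro-4aH-fluorene-1,4a-dicarboxylate (C3,C6-ene-dione)
Conditions: Rh2(cap)4 (cap = caprolactamate, 1 mol %), t-BuOOH (70 % in water, 5 equiv), 1,2-dichloroethane, 40 °C
Reagents that add atoms: tert-butyl hydroperoxide CC(C)(C)OO
Why: Radical allylic/benzylic C–H oxidation: C6H2 is the only benzylic methylene and is also γ to the enone, so it is converted selectively to the ketone (enone to ene-dione).

**Step 9**
Reactants: 14 ene-dione
Product: 15 di-tert-butyl cis-7-methoxy-2,9-dioxo-1,2,3,4,9,9a-hexahydro-4aH-fluorene-1,4a-dicarboxylate (H5 β, C20 β; C4 enolisable)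
Conditions: Zn dust, AcOH, rt; then DBU (10 mol %), CH2Cl2, rt
Reagents that add atoms: none
Why: Zn/AcOH reduction of a 2-ene-1,4-dione saturates C4=C5; C5 is now α to the indanone carbonyl and equilibrates to the less strained cis-fused hexahydrofluorenone, which places H5 on the face of C20.

**Step 10**
Reactants: 15 cis diketo diester
Product: 16 di-tert-butyl cis-7-methoxy-1-methyl-2,9-dioxo-hexahydrofluorene-1,4a-dicarboxylate (C18 β; C19 α)
Conditions: MeI, K2CO3, acetone, rt to 40 °C
Reagents that add atoms: iodomethane CI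
Why: β-Keto ester C-alkylation: only C4–H is acidic enough for K2CO3, and MeI approaches the enolate from the convex β face (the side of H5), away from the indanone plate folded under ring A, setting quaternary C4 with methyl β and ester α.

**Step 11**
Reactants: 16 methylated diketo diester
Product: 18 C3 enol triflate (C2=C3), via potassium enolate 17 (not isolated)
Conditions: KN(SiMe3)2, THF, −78 °C (16 added to base); then PhNTf2, −78 to 0 °C
Reagents that add atoms: N-phenylbis(trifluoromethanesulfonimide) O=S(=O)(N(c1ccccc1)S(=O)(=O)C(F)(F)F)C(F)(F)F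
Why: Kinetic enolisation and O-triflation: the C3 ketone can enolise only towards C2 because C4 is quaternary, and the tertiary C5–H, flanked by two quaternary carbons, is not removed by the bulky base at −78 °C.

**Step 12**
Reactants: 18 enol triflate
Product: 19 C2=C3 alkene (C3 deoxygenated)
Conditions: Pd(OAc)2 (5 mol %), PPh3 (10 mol %), HCO2H, Et3N, DMF, 60 °C
Reagents that add atoms: none
Why: Palladium-catalysed formate hydrogenolysis of a vinyl triflate (oxidative addition to zerovalent palladium, formate decarboxylation, reductive elimination) tolerates the aryl ketone and both esters.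

**Step 13**
Reactants: 19 alkene
Product: 20 di-tert-butyl cis-7-methoxy-1-methyl-9-oxo-hexahydrofluorene-1,4a-dicarboxylate (C6 aryl ketone; H5, C18, C20 β; C19 α)
Conditions: H2 (1 atm), Pd/C, EtOAc, rt
Reagents that add atoms: none
Why: Catalytic hydrogenation of the unhindered disubstituted alkene is faster than any reduction of the aryl ketone in neutral EtOAc; no stereocentre forms.

**Step 14**
Reactants: 20 aryl ketone
Product: 22 8β-allyl 6-ketone (9(11)-ene; 13-methoxy-13(14)-ene; C19 and C20 tert-butyl esters), via potassium dienolate 21 (not isolated)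
Conditions: K (2.5 equiv), NH3/THF, t-BuOH (1.0 equiv), −78 °C; LiBr; allyl bromide, −78 °C; solid NH4Cl
Reagents that add atoms: allyl bromide C=CCBr
Why: Birch reduction–alkylation of an aromatic ketone: protonation para to the acyl carbon (C12) leaves the C6–C8 dienolate, which is allylated at C8 from the convex β face (flanked by H5 rather than C4 and C1). This sets quaternary C8 and leaves C13 as an enol ether; the easily reduced aryl ketone takes up the limited metal before the hindered esters.

**Step 15**
Reactants: 22 allyl ketone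
Product: 23 C6 methoxymethylidene derivative (E/Z mixture)
Conditions: Ph3P(CH2OMe)Cl (4 equiv), KOt-Bu, THF, 0 to 50 °C
Reagents that add atoms: (methoxymethyl)triphenylphosphonium chloride COC[P+](c1ccccc1)(c1ccccc1)c1ccccc1.[Cl-]
Why: Wittig methoxymethylenation reacts only at the single free carbonyl (C13 is still masked and the tert-butyl esters are inert) and brings in C7.

**Step 16**
Reactants: 23 bis(enol ether)
Product: 24 C7 aldehyde C13 ketone (C7 β; 9(11)-ene retained)
Conditions: 2 M HCl, THF, rt
Reagents that add atoms: water O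
Why: Acid hydrolysis of both enol ethers unmasks the C13 ketone and the C7 aldehyde; the epimerisable C6 centre settles under acid with the formyl group trans to the bulky C4 (C7 β, H6 α).

**Step 17**
Reactants: 24 keto aldehyde
Product: 25 C7 carboxylic acid
Conditions: NaClO2, NaH2PO4, 2-methyl-2-butene, t-BuOH/H2O, rt
Reagents that add atoms: sodium chlorite [Na+].[O-]Cl=O
Why: Pinnick oxidation converts only the aldehyde, and the alkene scavenger protects the allyl and ring alkenes from HOCl; C6 is unchanged.

**Step 18**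
Reactants: 25 acid
Product: 26 C7 methyl ester
Conditions: MeI, KHCO3, DMF, rt
Reagents that add atoms: iodomethane CI
Why: SN2 O-alkylation of the carboxylate is insensitive to hindrance at the acyl carbon, and the weak base does not move the β,γ-alkene; this makes C7 the only methyl ester.

**Step 19**
Reactants: 26 allyl methyl ester
Product: 28 C16 aldehyde (C8 β-CH2CHO), via vicinal diol 27 (not isolated)
Conditions: OsO4 (2 mol %), NaIO4 (4 equiv), 2,6-lutidine, dioxane/H2O, rt
Reagents that add atoms: osmium tetroxide O=[Os](=O)(=O)=O; sodium periodate [Na+].[O-]I(=O)(=O)=O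
Why: Lemieux–Johnson cleavage attacks the monosubstituted allyl alkene far faster than the 9(11)-alkene, which is buried between two quaternary carbons.

**Step 20**
Reactants: 28 unsaturated keto aldehyde
Product: 29 saturated keto aldehyde (H9 β; B/C cis)
Conditions: [Ir(cod)(PCy3)(py)]PF6 (10 mol %), H2 (10 bar), CH2Cl2, rt
Reagents that add atoms: none
Why: Carbonyl-directed homogeneous hydrogenation: the cationic iridium catalyst binds the β-face carbonyls around the alkene (C20 ester, C7 ester, C16 aldehyde) and delivers H2 to that face, setting H9 β, cis to C15, the same cis-hydrindane outcome seen with angularly substituted hydrindenes.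

**Step 21**
Reactants: 29 keto aldehyde
Product: 30 13,16-cis-diol (ring D closed)
Conditions: SmI2 (3 equiv), t-BuOH (2 equiv), THF, −78 °C to rt
Reagents that add atoms: none
Why: SmI2 intramolecular pinacol coupling joins C13 and C16 into the five-membered ring; the β-oriented C15–C16 arm can reach C13 from only one face, which fixes C13, and samarium chelation gives the cis-diol (C16 is removed in step 22).

**Step 22**
Reactants: 30 diol
Product: 31 13-hydroxy-16-ketone
Conditions: IBX, DMSO, rt
Reagents that add atoms: none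
Why: IBX oxidises the secondary alcohol of a 1,2-diol to the α-ketol without C–C cleavage; the tertiary C13–OH is untouched.

**Step 23**
Reactants: 31 ketol
Product: 32 13-O-trimethylsilyl 16-ketone
Conditions: N-(trimethylsilyl)imidazole, CH2Cl2, rt
Reagents that add atoms: N-(trimethylsilyl)imidazole C[Si](C)(C)n1ccnc1
Why: Silylation of the bridgehead alcohol blocks the base-induced α-ketol (acyloin) rearrangement of rings C/D in the next step.

**Step 24**
Reactants: 32 silyloxy ketone
Product: 33 16-methylidene 13-O-trimethylsilyl triester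
Conditions: Ph3PCH3Br (3 equiv), KOt-Bu, THF, 0 °C to rt
Reagents that add atoms: methyltriphenylphosphonium bromide C[P+](c1ccccc1)(c1ccccc1)c1ccccc1.[Br-]
Why: Wittig methylenation of the unhindered cyclopentanone carbonyl is much faster than attack on the hindered esters, and C6 already holds its thermodynamic configuration.

**Step 25**
Reactants: 33 protected triester
Product: 35 target (7-methyl ester 19,20-diacid), via tris(trimethylsilyl) derivative 34 (not isolated)
Conditions: TMSOTf (4 equiv), 2,6-lutidine (6 equiv), CH2Cl2, 0 °C to rt; then H2O/THF, citric acid (cat.), rt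
Reagents that add atoms: none
Why: Silyl triflate-mediated tert-butyl ester cleavage (O-silylation, loss of isobutene) runs under buffered non-protic conditions that spare the methyl ester and the acid-sensitive 13-oxy-16-ene unit; mild hydrolysis then removes all three silyl groups without touching a stereocentre.

**Compound list**
1 | 3-methoxyphenylacetic acid | COc1cccc(CC(=O)O)c1 | starting material
2 | mono-tert-butyl malonate | CC(C)(C)OC(=O)CC(=O)O | starting material
3 | 1-[(3-methoxyphenyl)acetyl]imidazole (acyl imidazolide) | COc1cccc(CC(=O)n2ccnc2)c1 | intermediate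
4 | tert-butyl 4-(3-methoxyphenyl)-3-oxobutanoate | COc1cccc(CC(=O)CC(=O)OC(C)(C)C)c1 | intermediate
5 | tert-butyl 2-diazo-4-(3-methoxyphenyl)-3-oxobutanoate | COc1cccc(CC(=O)C(=[N+]=[N-])C(=O)OC(C)(C)C)c1 | intermediate
6 | tert-butyl 5-methoxy-2-oxoindane-1-carboxylate (fragment 1; enolised) | COc1ccc2c(c1)CC(=O)C2C(=O)OC(C)(C)C | intermediate
7 | tert-butyl acetate | CC(=O)OC(C)(C)C | starting material
8 | acrolein | C=CC=O | starting material
9 | lithium enolate of tert-butyl acetate | [Li+].C=C([O-])OC(C)(C)C | intermediate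
10 | tert-butyl 3-hydroxypent-4-enoate (racemic) | C=CC(O)CC(=O)OC(C)(C)C | intermediate
11 | tert-butyl 3-oxopent-4-enoate (fragment 2) | C=CC(=O)CC(=O)OC(C)(C)C | intermediate
12 | tert-butyl (1S)-1-(5-tert-butoxy-3,5-dioxopentyl)-5-methoxy-2-oxoindane-1-carboxylate | COc1ccc2c(c1)CC(=O)[C@@]2(CCC(=O)CC(=O)OC(C)(C)C)C(=O)OC(C)(C)C | intermediate
13 | tricyclic enone diester (C3 ketone, C4=C5) | COc1ccc2c(c1)CC1=C(C(=O)OC(C)(C)C)C(=O)CC[C@@]12C(=O)OC(C)(C)C | intermediate
14 | C3,C6-ene-dione diester | COc1ccc2c(c1)C(=O)C1=C(C(=O)OC(C)(C)C)C(=O)CC[C@@]12C(=O)OC(C)(C)C | intermediate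
15 | cis-fused C3,C6-diketo diester (H5 and C20 β; C4 enolisable) | COc1ccc2c(c1)C(=O)[C@H]1[C@]2(C(=O)OC(C)(C)C)CCC(=O)C1C(=O)OC(C)(C)C | intermediate
16 | C4-methylated diketo diester (C18 β, C19 α) | COc1ccc2c(c1)C(=O)[C@H]1[C@]2(C(=O)OC(C)(C)C)CCC(=O)[C@@]1(C)C(=O)OC(C)(C)C | intermediate
17 | potassium C2–C3 enolate of 16 | [K+].COc1ccc2c(c1)C(=O)[C@H]1[C@]2(C(=O)OC(C)(C)C)CC=C([O-])[C@@]1(C)C(=O)OC(C)(C)C | intermediate
18 | C3 enol triflate | COc1ccc2c(c1)C(=O)[C@H]1[C@]2(C(=O)OC(C)(C)C)CC=C(OS(=O)(=O)C(F)(F)F)[C@@]1(C)C(=O)OC(C)(C)C | intermediate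
19 | C2=C3 alkene | COc1ccc2c(c1)C(=O)[C@H]1[C@]2(C(=O)OC(C)(C)C)CC=C[C@@]1(C)C(=O)OC(C)(C)C | intermediate
20 | cis-fused 7-methoxy-1-methyl-9-oxohexahydrofluorene-1,4a-dicarboxylate di-tert-butyl ester | COc1ccc2c(c1)C(=O)[C@H]1[C@]2(C(=O)OC(C)(C)C)CCC[C@@]1(C)C(=O)OC(C)(C)C | intermediate
21 | potassium C6–C8 dienolate from Birch reduction | [K+].[O-]C1=C2C=C(OC)CC=C2[C@@]2(C(=O)OC(C)(C)C)CCC[C@@](C)(C(=O)OC(C)(C)C)[C@@H]12 | intermediate
22 | 8β-allyl 6-ketone, 9(11)-ene, 13-methyl enol ether | C=CC[C@]12C=C(OC)CC=C1[C@@]1(C(=O)OC(C)(C)C)CCC[C@@](C)(C(=O)OC(C)(C)C)[C@H]1C2=O | intermediate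
23 | C6 methoxymethylidene bis(enol ether) (E/Z) | C=CC[C@]12C=C(OC)CC=C1[C@@]1(C(=O)OC(C)(C)C)CCC[C@@](C)(C(=O)OC(C)(C)C)[C@H]1C2=COC | intermediate
24 | C7 aldehyde, C13 ketone, 9(11)-ene | C=CC[C@]12CC(=O)CC=C1[C@@]1(C(=O)OC(C)(C)C)CCC[C@@](C)(C(=O)OC(C)(C)C)[C@H]1[C@@H]2C=O | intermediate
25 | C7 carboxylic acid | C=CC[C@]12CC(=O)CC=C1[C@@]1(C(=O)OC(C)(C)C)CCC[C@@](C)(C(=O)OC(C)(C)C)[C@H]1[C@@H]2C(=O)O | intermediate
26 | C7 methyl ester | C=CC[C@]12CC(=O)CC=C1[C@@]1(C(=O)OC(C)(C)C)CCC[C@@](C)(C(=O)OC(C)(C)C)[C@H]1[C@@H]2C(=O)OC | intermediate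
27 | 16,17-diol (C16 epimers) | OCC(O)C[C@]12CC(=O)CC=C1[C@@]1(C(=O)OC(C)(C)C)CCC[C@@](C)(C(=O)OC(C)(C)C)[C@H]1[C@@H]2C(=O)OC | intermediate
28 | C16 aldehyde, 9(11)-ene | O=CC[C@]12CC(=O)CC=C1[C@@]1(C(=O)OC(C)(C)C)CCC[C@@](C)(C(=O)OC(C)(C)C)[C@H]1[C@@H]2C(=O)OC | intermediate
29 | saturated C13 ketone C16 aldehyde (H9 β) | O=CC[C@]12CC(=O)CC[C@H]1[C@@]1(C(=O)OC(C)(C)C)CCC[C@@](C)(C(=O)OC(C)(C)C)[C@H]1[C@@H]2C(=O)OC | intermediate
30 | tetracyclic 13,16-cis-diol | O[C@@H]1C[C@]23C[C@@]1(O)CC[C@H]2[C@@]1(C(=O)OC(C)(C)C)CCC[C@@](C)(C(=O)OC(C)(C)C)[C@H]1[C@@H]3C(=O)OC | intermediate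
31 | 13-hydroxy-16-ketone | O=C1C[C@]23C[C@@]1(O)CC[C@H]2[C@@]1(C(=O)OC(C)(C)C)CCC[C@@](C)(C(=O)OC(C)(C)C)[C@H]1[C@@H]3C(=O)OC | intermediate
32 | 13-O-trimethylsilyl 16-ketone | O=C1C[C@]23C[C@@]1(O[Si](C)(C)C)CC[C@H]2[C@@]1(C(=O)OC(C)(C)C)CCC[C@@](C)(C(=O)OC(C)(C)C)[C@H]1[C@@H]3C(=O)OC | intermediate
33 | 16-methylidene 13-O-trimethylsilyl 7-methyl 19,20-di-tert-butyl triester | C=C1C[C@]23C[C@@]1(O[Si](C)(C)C)CC[C@H]2[C@@]1(C(=O)OC(C)(C)C)CCC[C@@](C)(C(=O)OC(C)(C)C)[C@H]1[C@@H]3C(=O)OC | intermediate
34 | 13-O-trimethylsilyl 19,20-bis(trimethylsilyl) ester | C=C1C[C@]23C[C@@]1(O[Si](C)(C)C)CC[C@H]2[C@@]1(C(=O)O[Si](C)(C)C)CCC[C@@](C)(C(=O)O[Si](C)(C)C)[C@H]1[C@@H]3C(=O)OC | intermediate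
35 | CNP0285449.1 (13-hydroxy-16-ene 7-methyl ester 19,20-dioic acid) | C=C1C[C@]23C[C@@]1(O)CC[C@H]2[C@@]1(C(=O)O)CCC[C@@](C)(C(=O)O)[C@H]1[C@@H]3C(=O)OC | target

Total step count: 25. Longest linear sequence: 23 steps (steps 1–3 and 6–25).

**Three steps most likely to fail**

Step 14 (Birch reduction–allylation). The ketone may be over-reduced to the benzylic alcohol, or trapping at C8 may be inefficient. The fallback separates reduction from C–C bond formation. It sets out from 20: run the K/NH3 reduction with excess t-BuOH and a proton quench, then conjugate the dihydro ketone with NaOMe in MeOH to the 8(9)-en-6-one 13-methyl dienol ether F1. Thermodynamic deprotonation of F1 at C11 (KOt-Bu, t-BuOH/THF) and deconjugative α-allylation of the extended enolate at C8 with allyl bromide, again from the β face, comes back to the route at 22.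

Step 15 (Wittig on the C6 ketone). The carbonyl lies between a quaternary and a hindered tertiary carbon and may only enolise with the bulky ylide. The fallback uses a small sulfur ylide and a rearrangement in place of an olefination. It sets out from 22: dimethylsulfonium methylide (Me3SI, NaH, DMSO/THF) gives the C6 spiro-epoxide F2. Meinwald rearrangement with MgBr2·OEt2 in Et2O, followed by 2 M HCl in THF (hydride shift to the aldehyde, enol ether hydrolysis, C6 equilibration), comes back at 24.

Step 20 (hydrogenation of the 9(11)-alkene). The alkene sits between two quaternary carbons, so both rate and facial control are uncertain. The fallback replaces hydrogen delivery at C9 by a thermodynamic protonation. It sets out from 26: DBU in toluene at 60 °C moves the alkene into conjugation through the C12 dienolate and gives the 11(12)-en-13-one F3, in which C9–H adopts the more stable cis B/C fusion (H9 β). Conjugate reduction with [(Ph3P)CuH]6 in benzene leaves the allyl group alone and gives the saturated allyl ketone F4. OsO4/NaIO4 cleavage of F4 comes back at 29.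

**Further compounds**
F1 | step 14 | 8(9)-en-6-one 13-methyl dienol ether | COC1=CC2=C(CC1)[C@@]1(C(=O)OC(C)(C)C)CCC[C@@](C)(C(=O)OC(C)(C)C)[C@H]1C2=O
F2 | step 15 | C6 spiro-epoxide of 22 (C6 configuration not defined) | C=CC[C@]12C=C(OC)CC=C1[C@@]1(C(=O)OC(C)(C)C)CCC[C@@](C)(C(=O)OC(C)(C)C)[C@H]1C21CO1
F3 | step 20 | 8β-allyl 11(12)-en-13-one 7-methyl ester (H9 β) | C=CC[C@]12CC(=O)C=C[C@H]1[C@@]1(C(=O)OC(C)(C)C)CCC[C@@](C)(C(=O)OC(C)(C)C)[C@H]1[C@@H]2C(=O)OC
F4 | step 20 | 8β-allyl saturated 13-ketone 7-methyl ester (H9 β) | C=CC[C@]12CC(=O)CC[C@H]1[C@@]1(C(=O)OC(C)(C)C)CCC[C@@](C)(C(=O)OC(C)(C)C)[C@H]1[C@@H]2C(=O)OC
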